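**Retrosynthetic overview**

1. Lettering: ring C is the central ring (aryl ethers at C1 and C5 to the two arms, at C6 to the chlorinated ring E, OH at C3). In each arm ring B carries O–ring A at B1, OH at B3 and B5, O–ring C at B4 and ring D at B6.
2. Feature used: on rings C, B and A the inter-ring ether oxygen (at C6, at B4, at position 1 of ring A) lies between two ring oxygens and para to a fourth oxygen (at C3, at B1, at position 4 of ring A). Writing that para oxygen as a formyl group makes the crowded carbon an SNAr site for fluoride displacement, and Dakin oxidation afterwards gives the oxygen back.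
3. Disconnections, backwards: seventeen O–Me bonds; the two B6–D biaryl bonds (Suzuki); the two ethers from B1 to position 1 of ring A (SNAr with fluoroaldehyde 5); the two C1/C5–O–B4 ethers (double SNAr of core diol 15 with 5); the C6–O–E ether (SNAr of ring E phenol 10 on 7, the MOM analogue of 5).
4. Order: no ring is built. The purchased arene rings are joined in the order C–E, then B, then A, then D, and each phenol for the next round arises from a formyl group.

Key step: step 11

Remark: the target has no stereocentre, and the B6–D axes are not stereogenic because ring D carries two identical ortho groups. 3,5-Dimethoxybenzaldehyde, 2-chloro-1,3-dimethoxybenzene and 2,4,6-trimethoxyphenylboronic acid are taken as commercial.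

**Route**

Step 1
Reactants: 1 3,5-dimethoxybenzaldehyde
Product: 2 1-(dimethoxymethyl)-3,5-dimethoxybenzene
Conditions: HC(OMe)3, MeOH, TsOH·H2O (cat.), rt
Reagents that add atoms: trimethyl orthoformate, COC(OC)OC; methanol, CO
Why: Acid-catalysed acetalisation, with the orthoformate removing water, masks the aldehyde against butyllithium.

Step 2
Reactants: 2 1-(dimethoxymethyl)-3,5-dimethoxybenzene
Product: 5 4-fluoro-3,5-dimethoxybenzaldehyde, via lithio acetal 3 (not isolated), via fluoro acetal 4 (not isolated)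
Conditions: n-BuLi, THF, 0 °C; NFSI, –78 °C to rt; then 2 M HCl, rt
Reagents that add atoms: N-fluorobenzenesulfonimide, O=S(=O)(c1ccccc1)N(F)S(=O)(=O)c1ccccc1; water, O
Why: Directed ortho-metalation should take place at C4, the position flanked by both methoxy groups, the aryllithium is fluorinated by the electrophilic N–F reagent, and the acidic work-up hydrolyses the acetal.

Step 3
Reactants: 5 4-fluoro-3,5-dimethoxybenzaldehyde
Product: 6 4-fluoro-3,5-dihydroxybenzaldehyde
Conditions: BBr3, CH2Cl2, –78 °C to rt; then H2O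
Reagents that add atoms: none
Why: Lewis-acid cleavage of aryl methyl ethers by BBr3 leaves the C–F bond intact and the aldehyde is returned on aqueous work-up.

Step 4
Reactants: 6 4-fluoro-3,5-dihydroxybenzaldehyde
Product: 7 4-fluoro-3,5-bis(methoxymethoxy)benzaldehyde
Conditions: MOMCl, i-Pr2NEt, CH2Cl2, 0 °C to rt
Reagents that add atoms: chloromethyl methyl ether, COCCl
Why: O-alkylation of both phenols with the α-chloro ether gives MOM ethers that are stable to base and peracid and can later be removed without touching methyl ethers.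

Step 5
Reactants: 8 2-chloro-1,3-dimethoxybenzene
Product: 9 2-(4-chloro-3,5-dimethoxyphenyl)-4,4,5,5-tetramethyl-1,3,2-dioxaborolane
Conditions: B2pin2 (1.0 equiv), [Ir(OMe)(cod)]2 (1.5 mol%), 4,4'-di-tert-butyl-2,2'-bipyridine (3 mol%), THF, 80 °C
Reagents that add atoms: bis(pinacolato)diboron, CC1(C)OB(OC1(C)C)B1OC(C)(C)C(C)(C)O1
Why: Sterically governed iridium-catalysed C–H borylation should functionalise C5, the only C–H not ortho to a substituent, and does not touch the C–Cl bond.

Step 6
Reactants: 9 2-(4-chloro-3,5-dimethoxyphenyl)-4,4,5,5-tetramethyl-1,3,2-dioxaborolane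
Product: 10 4-chloro-3,5-dimethoxyphenol
Conditions: 30% H2O2, NaOH aq, THF, 0 °C to rt; then HCl aq
Reagents that add atoms: hydrogen peroxide, OO
Why: Oxidation of the arylboronate by alkaline hydroperoxide (aryl shift from boron to oxygen) gives the phenol at the borylated carbon.

Step 7
Reactants: 7 4-fluoro-3,5-bis(methoxymethoxy)benzaldehyde; 10 4-chloro-3,5-dimethoxyphenol
Product: 11 4-(4-chloro-3,5-dimethoxyphenoxy)-3,5-bis(methoxymethoxy)benzaldehyde
Conditions: K2CO3, DMSO, 100 °C, N2
Reagents that add atoms: none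
Why: SNAr (addition–elimination) of an unhindered phenoxide at the fluoride para to the formyl group, a simpler case of the key reaction, forms the C6–O–E ether.

Step 8
Reactants: 11 4-(4-chloro-3,5-dimethoxyphenoxy)-3,5-bis(methoxymethoxy)benzaldehyde
Product: 13 4-(4-chloro-3,5-dimethoxyphenoxy)-3,5-bis(methoxymethoxy)phenol, via aryl formate 12 (not isolated)
Conditions: mCPBA, CH2Cl2, 0 °C to rt; then K2CO3, MeOH, rt
Reagents that add atoms: 3-chloroperoxybenzoic acid, OOC(=O)c1cccc(Cl)c1
Why: Dakin-type oxidation, in which Baeyer–Villiger migration of the oxygen-rich aryl group gives the formate and carbonate in methanol cleaves it to the phenol.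

Step 9
Reactants: 13 4-(4-chloro-3,5-dimethoxyphenoxy)-3,5-bis(methoxymethoxy)phenol
Product: 14 2-(4-chloro-3,5-dimethoxyphenoxy)-5-methoxy-1,3-bis(methoxymethoxy)benzene
Conditions: MeI, K2CO3, acetone, reflux
Reagents that add atoms: iodomethane, CI
Why: Williamson methylation of the only free phenol installs the C3 methyl ether.

Step 10
Reactants: 14 2-(4-chloro-3,5-dimethoxyphenoxy)-5-methoxy-1,3-bis(methoxymethoxy)benzene
Product: 15 core diol 2-(4-chloro-3,5-dimethoxyphenoxy)-5-methoxybenzene-1,3-diol
Conditions: HCl (cat.), MeOH, 50 °C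
Reagents that add atoms: none
Why: Acid-catalysed acetal cleavage removes both MOM groups, while aryl methyl ethers, the diaryl ether and the aryl chloride are inert.

Step 11
Reactants: 15 core diol 2-(4-chloro-3,5-dimethoxyphenoxy)-5-methoxybenzene-1,3-diol; 5 4-fluoro-3,5-dimethoxybenzaldehyde (2.5 equiv)
Product: 16 four-ring dialdehyde 4,4'-{[2-(4-chloro-3,5-dimethoxyphenoxy)-5-methoxy-1,3-phenylene]bis(oxy)}bis(3,5-dimethoxybenzaldehyde)
Conditions: Cs2CO3, 4 Å molecular sieves, DMSO, 110 °C, N2
Reagents that add atoms: none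
Why: Each caesium phenoxide of 15 adds to C4 of 5 to give a Meisenheimer anion whose charge is taken up by the para formyl group, and loss of fluoride restores the arene, so that two such events form the C1–O–B4 and C5–O–B4 bonds. The closest known reaction type is the SNAr etherification of phenoxides with 4-fluorobenzaldehydes, here at a fluoride flanked by two methoxy groups, which is the reason for the small fluoride leaving group, the loosely paired caesium phenoxide and the dipolar aprotic solvent. No ring is closed and no stereocentre is formed. The selectivity needed is site selectivity: the two phenols of 15 are related by the mirror plane through C3 and C6 and need no differentiation, 5 has a single activated leaving group, and the C–Cl bond of ring E sits on an electron-rich ring without an acceptor and cannot compete. An excess of 5 should drive the second substitution, which is slower than the first because the neighbouring aryloxy groups crowd the remaining phenoxide.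

Step 12
Reactants: 16 four-ring dialdehyde
Product: 18 four-ring bisphenol 4,4'-{[2-(4-chloro-3,5-dimethoxyphenoxy)-5-methoxy-1,3-phenylene]bis(oxy)}bis(3,5-dimethoxyphenol), via bis-formate 17 (not isolated)
Conditions: mCPBA (2.4 equiv), CH2Cl2, 0 °C to rt; then K2CO3, MeOH, rt
Reagents that add atoms: 3-chloroperoxybenzoic acid, OOC(=O)c1cccc(Cl)c1
Why: Two-fold Dakin-type oxidation (Baeyer–Villiger aryl migration, then formate methanolysis) turns both formyl groups into the B1 phenols, as in step 8.

Step 13
Reactants: 18 four-ring bisphenol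
Product: 19 four-ring bis(bromophenol) 4,4'-{[2-(4-chloro-3,5-dimethoxyphenoxy)-5-methoxy-1,3-phenylene]bis(oxy)}bis(2-bromo-3,5-dimethoxyphenol)
Conditions: NBS (2.0 equiv), i-Pr2NH (10 mol%), CH2Cl2, –78 to –20 °C
Reagents that add atoms: N-bromosuccinimide, O=C1CCC(=O)N1Br
Why: Electrophilic aromatic bromination, amine-mediated so that bromine is delivered next to the hydroxyl, is directed by the free B1 phenol to its ortho carbon (B2 and B6 are equivalent and the para position is blocked), the phenol rings being the most activated rings of 18 and the first bromine slowing a second attack on the same ring.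

Step 14
Reactants: 19 four-ring bis(bromophenol); 5 4-fluoro-3,5-dimethoxybenzaldehyde (2.5 equiv)
Product: 20 six-ring dibromo dialdehyde 4,4'-{[2-(4-chloro-3,5-dimethoxyphenoxy)-5-methoxy-1,3-phenylene]bis[oxy(2-bromo-3,5-dimethoxy-4,1-phenylene)oxy]}bis(3,5-dimethoxybenzaldehyde)
Conditions: Cs2CO3, 4 Å molecular sieves, DMSO, 120 °C, N2
Reagents that add atoms: none
Why: Second round of the SNAr etherification, in which the B1 phenoxides, carrying only a small ortho bromine, displace the fluoride of 5 and attach both ring A precursors.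

Step 15
Reactants: 20 six-ring dibromo dialdehyde
Product: 22 six-ring dibromo bisphenol 4,4'-{[2-(4-chloro-3,5-dimethoxyphenoxy)-5-methoxy-1,3-phenylene]bis[oxy(2-bromo-3,5-dimethoxy-4,1-phenylene)oxy]}bis(3,5-dimethoxyphenol), via bis-formate 21 (not isolated)
Conditions: mCPBA (2.4 equiv), CH2Cl2, 0 °C to rt; then K2CO3, MeOH, rt
Reagents that add atoms: 3-chloroperoxybenzoic acid, OOC(=O)c1cccc(Cl)c1
Why: Dakin-type oxidation exchanges formyl for hydroxyl at position 4 of each ring A, and it is placed before ring D is introduced so that the very electron-rich trimethoxyphenyl rings never meet the peracid.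

Step 16
Reactants: 22 six-ring dibromo bisphenol; 23 2,4,6-trimethoxyphenylboronic acid (6 equiv, in portions)
Product: 24 eight-ring bisphenol (heptadeca-O-methyl ether of the target)
Conditions: Pd(OAc)2 (10 mol%), SPhos (2-dicyclohexylphosphino-2',6'-dimethoxybiphenyl, 20 mol%), K3PO4, toluene/H2O 10:1, 100 °C
Reagents that add atoms: none
Why: Suzuki–Miyaura coupling with a bulky dialkylbiarylphosphine is the established way to tetra-ortho-substituted biaryls from 2,6-dialkoxyphenylboronic acids, oxidative addition into C–Br should be much faster than into the hindered electron-rich C–Cl bond of ring E, and free phenols are tolerated.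

Step 17
Reactants: 24 eight-ring bisphenol
Product: 25 target CNP0275555.0
Conditions: BBr3 (about 50 equiv), CH2Cl2, –78 °C to rt; then H2O, 0 °C, under argon
Reagents that add atoms: none
Why: Exhaustive BBr3 cleavage of all seventeen aryl methyl ethers, with diaryl ethers, biaryl bonds and the aryl chloride stable to the reagent.

**Compound list**

1 | 3,5-dimethoxybenzaldehyde | COc1cc(C=O)cc(OC)c1 | starting material
2 | 1-(dimethoxymethyl)-3,5-dimethoxybenzene | COc1cc(cc(OC)c1)C(OC)OC | intermediate
3 | [4-(dimethoxymethyl)-2,6-dimethoxyphenyl]lithium (lithio acetal) | [Li]c1c(OC)cc(cc1OC)C(OC)OC | intermediate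
4 | 5-(dimethoxymethyl)-2-fluoro-1,3-dimethoxybenzene (fluoro acetal) | COc1cc(cc(OC)c1F)C(OC)OC | intermediate
5 | 4-fluoro-3,5-dimethoxybenzaldehyde | COc1cc(C=O)cc(OC)c1F | intermediate
6 | 4-fluoro-3,5-dihydroxybenzaldehyde | O=Cc1cc(O)c(F)c(O)c1 | intermediate
7 | 4-fluoro-3,5-bis(methoxymethoxy)benzaldehyde | COCOc1cc(C=O)cc(OCOC)c1F | intermediate
8 | 2-chloro-1,3-dimethoxybenzene | COc1cccc(OC)c1Cl | starting material
9 | 2-(4-chloro-3,5-dimethoxyphenyl)-4,4,5,5-tetramethyl-1,3,2-dioxaborolane | COc1cc(cc(OC)c1Cl)B1OC(C)(C)C(C)(C)O1 | intermediate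
10 | 4-chloro-3,5-dimethoxyphenol | COc1cc(O)cc(OC)c1Cl | intermediate
11 | 4-(4-chloro-3,5-dimethoxyphenoxy)-3,5-bis(methoxymethoxy)benzaldehyde | COCOc1cc(C=O)cc(OCOC)c1Oc1cc(OC)c(Cl)c(OC)c1 | intermediate
12 | 4-(4-chloro-3,5-dimethoxyphenoxy)-3,5-bis(methoxymethoxy)phenyl formate | COCOc1cc(OC=O)cc(OCOC)c1Oc1cc(OC)c(Cl)c(OC)c1 | intermediate
13 | 4-(4-chloro-3,5-dimethoxyphenoxy)-3,5-bis(methoxymethoxy)phenol | COCOc1cc(O)cc(OCOC)c1Oc1cc(OC)c(Cl)c(OC)c1 | intermediate
14 | 2-(4-chloro-3,5-dimethoxyphenoxy)-5-methoxy-1,3-bis(methoxymethoxy)benzene | COCOc1cc(OC)cc(OCOC)c1Oc1cc(OC)c(Cl)c(OC)c1 | intermediate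
15 | 2-(4-chloro-3,5-dimethoxyphenoxy)-5-methoxybenzene-1,3-diol (core diol) | COc1cc(O)c(Oc2cc(OC)c(Cl)c(OC)c2)c(O)c1 | intermediate
16 | 4,4'-{[2-(4-chloro-3,5-dimethoxyphenoxy)-5-methoxy-1,3-phenylene]bis(oxy)}bis(3,5-dimethoxybenzaldehyde) (four-ring dialdehyde) | COc1cc(Oc2c(OC)cc(C=O)cc2OC)c(Oc2cc(OC)c(Cl)c(OC)c2)c(Oc2c(OC)cc(C=O)cc2OC)c1 | intermediate
17 | bis-formate of 16, formyloxy at both B1 positions | COc1cc(Oc2c(OC)cc(OC=O)cc2OC)c(Oc2cc(OC)c(Cl)c(OC)c2)c(Oc2c(OC)cc(OC=O)cc2OC)c1 | intermediate
18 | 4,4'-{[2-(4-chloro-3,5-dimethoxyphenoxy)-5-methoxy-1,3-phenylene]bis(oxy)}bis(3,5-dimethoxyphenol) (four-ring bisphenol) | COc1cc(Oc2c(OC)cc(O)cc2OC)c(Oc2cc(OC)c(Cl)c(OC)c2)c(Oc2c(OC)cc(O)cc2OC)c1 | intermediate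
19 | 4,4'-{[2-(4-chloro-3,5-dimethoxyphenoxy)-5-methoxy-1,3-phenylene]bis(oxy)}bis(2-bromo-3,5-dimethoxyphenol) | COc1cc(Oc2c(OC)cc(O)c(Br)c2OC)c(Oc2cc(OC)c(Cl)c(OC)c2)c(Oc2c(OC)cc(O)c(Br)c2OC)c1 | intermediate
20 | six-ring dibromo dialdehyde, each B1 oxygen bearing a 4-formyl-2,6-dimethoxyphenyl group | COc1cc(Oc2c(OC)cc(Oc3c(OC)cc(C=O)cc3OC)c(Br)c2OC)c(Oc2cc(OC)c(Cl)c(OC)c2)c(Oc2c(OC)cc(Oc3c(OC)cc(C=O)cc3OC)c(Br)c2OC)c1 | intermediate
21 | bis-formate of 20, formyloxy at position 4 of both rings A | COc1cc(Oc2c(OC)cc(Oc3c(OC)cc(OC=O)cc3OC)c(Br)c2OC)c(Oc2cc(OC)c(Cl)c(OC)c2)c(Oc2c(OC)cc(Oc3c(OC)cc(OC=O)cc3OC)c(Br)c2OC)c1 | intermediate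
22 | six-ring dibromo bisphenol, OH at position 4 of both rings A | COc1cc(Oc2c(OC)cc(Oc3c(OC)cc(O)cc3OC)c(Br)c2OC)c(Oc2cc(OC)c(Cl)c(OC)c2)c(Oc2c(OC)cc(Oc3c(OC)cc(O)cc3OC)c(Br)c2OC)c1 | intermediate
23 | 2,4,6-trimethoxyphenylboronic acid | COc1cc(OC)c(B(O)O)c(OC)c1 | starting material
24 | eight-ring bisphenol, heptadeca-O-methyl ether of the target with free OH at position 4 of both rings A | COc1cc(Oc2c(OC)cc(Oc3c(OC)cc(O)cc3OC)c(-c3c(OC)cc(OC)cc3OC)c2OC)c(Oc2cc(OC)c(Cl)c(OC)c2)c(Oc2c(OC)cc(Oc3c(OC)cc(O)cc3OC)c(-c3c(OC)cc(OC)cc3OC)c2OC)c1 | intermediate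
25 | CNP0275555.0 | Oc1cc(O)c(Oc2cc(O)c(Oc3cc(O)cc(Oc4c(O)cc(Oc5c(O)cc(O)cc5O)c(-c5c(O)cc(O)cc5O)c4O)c3Oc3cc(O)c(Cl)c(O)c3)c(O)c2-c2c(O)cc(O)cc2O)c(O)c1 | target

**Step count and risks**

Total steps: 17. Longest linear sequence: 15 steps (1 → 2 → 5 → 6 → 7 → 11 → 13 → 14 → 15 → 16 → 18 → 19 → 20 → 22 → 24 → 25); the ring E branch (steps 5 and 6) joins at step 7.

Steps most likely to fail:

Step 11 (key step). The displacement may stall after the first substitution, because the fluoride is shielded by two methoxy groups and the second phenoxide is crowded, and the aldehyde may degrade under base at the temperature that would then be needed. The fallback sets out from acetal 2 and core diol 15 and makes the same ethers by copper catalysis. Lithio acetal 3, generated as in step 2, would be quenched with I2 in place of NFSI to give 5-(dimethoxymethyl)-2-iodo-1,3-dimethoxybenzene F1. Acidic work-up would hydrolyse F1 to 4-iodo-3,5-dimethoxybenzaldehyde F2. Ullmann-type O-arylation of both phenols of 15 with F2 (CuI, picolinic acid, K3PO4, DMSO, 90 °C), which leaves the aryl chloride alone, would come back to the route at 16.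

Step 16. Protodeboronation of the 2,6-dialkoxyphenylboronic acid may outrun transmetalation at the doubly ortho-substituted bromide. That would leave the two-fold coupling incomplete, with hydrodebromination and some insertion into C–Cl as the time at temperature grows. The fallback sets out from dibromo dialdehyde 20, which has no acidic proton, and uses an arylzinc. Commercial 1,3,5-trimethoxybenzene (COc1cc(OC)cc(OC)c1) would be lithiated (n-BuLi, THF, 0 °C) to (2,4,6-trimethoxyphenyl)lithium F3, and F3 would be transmetalated with ZnCl2 to chloro(2,4,6-trimethoxyphenyl)zinc F4. Negishi coupling of F4 with 20 (Pd2(dba)3, RuPhos (2-dicyclohexylphosphino-2',6'-diisopropoxybiphenyl), THF, 70 °C) should give the eight-ring dialdehyde F5, in which position 4 of each ring A still carries its formyl group. Dakin oxidation of F5 under buffered conditions (mCPBA, NaHCO3, CH2Cl2, 0 °C; then K2CO3, MeOH) through the eight-ring bis-formate F6 would come back to the route at 24.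

Step 13. Site selectivity may be lost: bromine may enter ring C at C2 or C4 or ring E, or a ring B may be brominated twice. The fallback sets out from monomer 5 and core diol 15 and places the bromine before the rings are joined. Bromination of 5 (NBS, MeCN, rt) at the only position ortho and para to the two methoxy groups would give 2-bromo-4-fluoro-3,5-dimethoxybenzaldehyde F7. Double SNAr of 15 with F7 under the conditions of step 11, where fluoride para to the formyl group leaves far faster than bromide ortho to it, would give the four-ring dibromo dialdehyde F8, with bromine at B6 and formyl at B1 of each arm. Dakin oxidation of F8 (mCPBA, CH2Cl2; then K2CO3, MeOH) through the four-ring dibromo bis-formate F9 would come back to the route at 19.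

**Further compounds**

F1 | step 11 | 5-(dimethoxymethyl)-2-iodo-1,3-dimethoxybenzene | COc1cc(cc(OC)c1I)C(OC)OC
F2 | step 11 | 4-iodo-3,5-dimethoxybenzaldehyde | COc1cc(C=O)cc(OC)c1I
F3 | step 16 | (2,4,6-trimethoxyphenyl)lithium | [Li]c1c(OC)cc(OC)cc1OC
F4 | step 16 | chloro(2,4,6-trimethoxyphenyl)zinc | Cl[Zn]c1c(OC)cc(OC)cc1OC
F5 | step 16 | eight-ring dialdehyde | COc1cc(Oc2c(OC)cc(Oc3c(OC)cc(C=O)cc3OC)c(-c3c(OC)cc(OC)cc3OC)c2OC)c(Oc2cc(OC)c(Cl)c(OC)c2)c(Oc2c(OC)cc(Oc3c(OC)cc(C=O)cc3OC)c(-c3c(OC)cc(OC)cc3OC)c2OC)c1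
F6 | step 16 | eight-ring bis-formate | COc1cc(Oc2c(OC)cc(Oc3c(OC)cc(OC=O)cc3OC)c(-c3c(OC)cc(OC)cc3OC)c2OC)c(Oc2cc(OC)c(Cl)c(OC)c2)c(Oc2c(OC)cc(Oc3c(OC)cc(OC=O)cc3OC)c(-c3c(OC)cc(OC)cc3OC)c2OC)c1
F7 | step 13 | 2-bromo-4-fluoro-3,5-dimethoxybenzaldehyde | COc1cc(C=O)c(Br)c(OC)c1F
F8 | step 13 | four-ring dibromo dialdehyde | COc1cc(Oc2c(OC)cc(C=O)c(Br)c2OC)c(Oc2cc(OC)c(Cl)c(OC)c2)c(Oc2c(OC)cc(C=O)c(Br)c2OC)c1
F9 | step 13 | four-ring dibromo bis-formate | COc1cc(Oc2c(OC)cc(OC=O)c(Br)c2OC)c(Oc2cc(OC)c(Cl)c(OC)c2)c(Oc2c(OC)cc(OC=O)c(Br)c2OC)c1
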